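**Plan**

1. Cuts, in order: (a) the hemiketal O–C4 bond, which opens the bridged bicycle to its ring–chain tautomer, a 2',6'-dihydroxyflavanone; (b) the C3–C2 bond of the pyranone ring, leaving an α-diazoketone that carries ring B as a plain benzyl ether on O1; (c) the O1–CH2 ether bond, giving a ring A o-hydroxyacetophenone and a ring B benzyl alcohol.
2. Forward: ring A is dressed on 2,4-dihydroxy-6-methoxyacetophenone (allyl Claisen to C3, chromene annulation across O4/C5, cross-metathesis to prenyl). Ring B is then attached as the ether, the acetyl group becomes a diazoketone, the pyranone ring closes by 1,6 C–H insertion, and desilylation lets the hemiketal bridge close.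
3. Enabling feature: C2 (the CH bridgehead) is both α to the ring A ether oxygen O1 and benzylic to the 2,6-dioxygenated ring B. It sits 1,6 to C3 along C3–C4–C4a–C8a–O1–C2, and the 1,5 position is an oxygen with no hydrogen. A carbenoid at C3 therefore finds one strongly hydridic C–H bond in a six-membered transition state, and C2 needs no prior oxidation.
4. Second feature: the 2'-oxygen of ring B lies over C4, so the freed flavanone folds into the 2,6-dioxabicyclo[3.3.1]nonane (6,12-methanodibenzo[b,f][1,5]dioxocin) hemiketal.
5. Stereochemistry: C2 is set in the insertion by the chiral dirhodium carboxylate, which chooses between the two enantiotopic benzylic hydrogens. The hemiketal carbon follows from C2, because only the cis-bridged bicycle can form.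

Key step: step 9

Assumption: flavanone numbering (O1, C2, C3, C4, C4a, C8a, ring B primed) is used for the core, acetophenone numbering (C1 bears the acetyl) for steps 1–3; the bridged hemiketal is taken to be the resting form of the 2',6'-dihydroxyflavanone, as the target is drawn.
Assumption: the sense of induction of the prolinate catalyst is fixed on the first run; the catalyst is used as the enantiomer that delivers the drawn configuration.

**Route**

Step 1
Reactants: 1 2,4-dihydroxy-6-methoxyacetophenone; 2 allyl bromide
Product: 3 1-[4-(allyloxy)-2-hydroxy-6-methoxyphenyl]ethanone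
Conditions: K2CO3, acetone, reflux
Reagents that add atoms: none
Why: Williamson etherification; the 4-OH is the more acidic, non-chelated hydroxyl, so one equivalent of 2 should alkylate it while the hydrogen-bonded 2-OH stays free.

Step 2
Reactants: 3 1-[4-(allyloxy)-2-hydroxy-6-methoxyphenyl]ethanone
Product: 5 1-(3-allyl-2,4-dihydroxy-6-methoxyphenyl)ethanone, via ortho-dienone 4 (not isolated)
Conditions: PhNEt2, 200 °C
Reagents that add atoms: none
Why: aromatic Claisen rearrangement; the chelate between 2-OH and the acetyl group fixes more double-bond character in C3–C4, so the allyl group should migrate mainly to C3, and dienone 4 tautomerises to the phenol.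

Step 3
Reactants: 5 1-(3-allyl-2,4-dihydroxy-6-methoxyphenyl)ethanone; 6 3-methylbut-2-enal (prenal)
Product: 8 1-(8-allyl-7-hydroxy-5-methoxy-2,2-dimethyl-2H-chromen-6-yl)ethanone, via o-quinone methide 7 (not isolated)
Conditions: ethylenediammonium diacetate (20 mol%), xylene, 140 °C
Reagents that add atoms: none
Why: amine-salt-catalysed condensation of the phenol with the enal at C5 (the only free ring carbon), dehydration to o-quinone methide 7 and oxa-6π-electrocyclisation; only the 4-oxygen flanks C5, so a single chromene regioisomer can form.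

Step 4
Reactants: 8 1-(8-allyl-7-hydroxy-5-methoxy-2,2-dimethyl-2H-chromen-6-yl)ethanone; 9 2-methylbut-2-ene
Product: 10 1-[7-hydroxy-5-methoxy-2,2-dimethyl-8-(3-methylbut-2-enyl)-2H-chromen-6-yl]ethanone
Conditions: second-generation Grubbs catalyst (H2IMes)(PCy3)Cl2Ru=CHPh (5 mol%), 9 in excess, CH2Cl2, 40 °C
Reagents that add atoms: none
Why: olefin cross-metathesis of the terminal allyl group with excess 2-methylbut-2-ene should give the prenyl group, while the cis-disubstituted chromene alkene next to a quaternary carbon stays inert.

Step 5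
Reactants: 11 2,6-dihydroxybenzaldehyde
Product: 12 2,6-bis(tert-butyldimethylsilyloxy)benzaldehyde
Conditions: TBSCl, imidazole, DMF, rt
Reagents that add atoms: tert-butyldimethylsilyl chloride, CC(C)(C)[Si](C)(C)Cl
Why: standard imidazole-promoted silylation of both phenols; the silyl ethers are donors that tolerate the carbenoid and come off without acid or base.

Step 6
Reactants: 12 2,6-bis(tert-butyldimethylsilyloxy)benzaldehyde
Product: 13 [2,6-bis(tert-butyldimethylsilyloxy)phenyl]methanol
Conditions: NaBH4, MeOH/THF, 0 °C
Reagents that add atoms: none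
Why: borohydride reduction of the aldehyde; the low temperature and short contact time should prevent aryl-to-benzyl silyl migration.

Step 7
Reactants: 10 1-[7-hydroxy-5-methoxy-2,2-dimethyl-8-(3-methylbut-2-enyl)-2H-chromen-6-yl]ethanone; 13 [2,6-bis(tert-butyldimethylsilyloxy)phenyl]methanol
Product: 14 1-[7-{[2,6-bis(tert-butyldimethylsilyloxy)phenyl]methoxy}-5-methoxy-2,2-dimethyl-8-(3-methylbut-2-enyl)-2H-chromen-6-yl]ethanone
Conditions: PPh3, DIAD, THF, 0 °C to rt
Reagents that add atoms: none
Why: Mitsunobu etherification; the o-acylphenol is acidic enough, the benzylic oxyphosphonium ion is activated by two ortho silyloxy groups, and ring A has no free carbon, so only O-alkylation is possible.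

Step 8
Reactants: 14 (aryl benzyl ether methyl ketone)
Product: 16 2-diazo-1-[7-{[2,6-bis(tert-butyldimethylsilyloxy)phenyl]methoxy}-5-methoxy-2,2-dimethyl-8-(3-methylbut-2-enyl)-2H-chromen-6-yl]ethanone, via trifluoroacetyl diketone 15 (not isolated)
Conditions: LiN(SiMe3)2, THF, −78 °C; CF3CO2CH2CF3; 5% aq HCl work-up; then MsN3, Et3N, H2O, MeCN, rt
Reagents that add atoms: 2,2,2-trifluoroethyl trifluoroacetate, O=C(OCC(F)(F)F)C(F)(F)F (adds CF3CO, present in 15 only); methanesulfonyl azide, CS(=O)(=O)N=[N+]=[N-] (adds N2)
Why: detrifluoroacetylative diazo transfer; the kinetic enolate of the methyl ketone is trifluoroacetylated, and the activated 1,3-diketone takes up the diazo group from the sulfonyl azide with loss of the trifluoroacetyl group.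

Step 9
Reactants: 16 (α-diazoketone)
Product: 17 (2R)-2-[2,6-bis(tert-butyldimethylsilyloxy)phenyl]-5-methoxy-8,8-dimethyl-10-(3-methylbut-2-enyl)-2,3-dihydropyrano[3,2-g]chromen-4-one
Conditions: Rh2(BSP)4 [dirhodium tetrakis(N-benzenesulfonylprolinate)] (1 mol%; ligand antipode chosen for (2R)-17), CH2Cl2, slow addition of 16, 0 °C to rt
Reagents that add atoms: none
Why: The dirhodium carboxylate decomposes the diazoketone to an electrophilic rhodium carbenoid at C3, which inserts into one of the two enantiotopic C–H bonds of the O1–CH2–aryl group through a three-centre, hydride-transfer-like transition state and forms the C3–C2 bond with release of the catalyst. The closest known reaction type is the enantioselective intramolecular C–H insertion of 2-alkoxyaryl α-diazoketones next to the ether oxygen, which gives chroman-4-ones under chiral divalent rhodium carboxylates. The pyranone ring closes in the 1,6 mode (six-membered ring, carbenoid carbon endocyclic) through a chair-like transition state, and no other ring closes in this step. The new stereocenter C2 is controlled by the chiral prolinate ligand shell, which selects one of the two benzylic hydrogens. The step needs selectivity for this C–H bond over attack on the ether oxygen (oxonium ylide, then 1,2-benzyl shift), over the O–CH3 hydrogens and over the alkenes: the 1,5 position is an oxygen without hydrogen, the benzylic C–H is the most hydridic because the developing charge is taken up by O1 and the two ortho silyloxy groups, the methoxy hydrogens are primary and not benzylic, ring A has no free carbon, and both alkenes sit meta or para to the acyl group, out of reach. Slow addition at low concentration in a non-coordinating solvent should suppress carbene dimerisation.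

Step 10
Reactants: 17 (silyl-protected (2R)-flavanone)
Product: 19 target CNP0170313.2 (bridged hemiketal; 2R,4R; ring B 2'-oxygen bonded to C4; OH on C4), via flavanone diol 18 (not isolated)
Conditions: Et3N·3HF, THF, rt
Reagents that add atoms: none
Why: fluoride cleaves both aryl silyl ethers without base, and the freed 2'-OH adds to the C4 ketone (ring–chain tautomerism) to give the hemiketal, whose configuration is dictated by C2 because only the cis-bridged bicycle can form; the non-basic medium should avoid retro-oxa-Michael opening, which would racemise C2.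

**Compound list**

1 | 2,4-dihydroxy-6-methoxyacetophenone | CC(=O)c1c(O)cc(O)cc1OC | starting material
2 | allyl bromide | C=CCBr | starting material
3 | 1-[4-(allyloxy)-2-hydroxy-6-methoxyphenyl]ethanone | CC(=O)c1c(O)cc(OCC=C)cc1OC | intermediate
4 | ortho-dienone of the Claisen rearrangement (formed in the flask) | CC(=O)C1=C(O)C(CC=C)C(=O)C=C1OC | intermediate
5 | 1-(3-allyl-2,4-dihydroxy-6-methoxyphenyl)ethanone | CC(=O)c1c(O)c(CC=C)c(O)cc1OC | intermediate
6 | 3-methylbut-2-enal (prenal) | CC(C)=CC=O | starting material
7 | o-quinone methide from 5 and 6 (formed in the flask) | CC(=O)C1=C(OC)C(=CC=C(C)C)C(=O)C(CC=C)=C1O | intermediate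
8 | 1-(8-allyl-7-hydroxy-5-methoxy-2,2-dimethyl-2H-chromen-6-yl)ethanone | CC(=O)c1c(OC)c2C=CC(C)(C)Oc2c(CC=C)c1O | intermediate
9 | 2-methylbut-2-ene | CC=C(C)C | starting material
10 | 1-[7-hydroxy-5-methoxy-2,2-dimethyl-8-(3-methylbut-2-enyl)-2H-chromen-6-yl]ethanone | CC(=O)c1c(OC)c2C=CC(C)(C)Oc2c(CC=C(C)C)c1O | intermediate
11 | 2,6-dihydroxybenzaldehyde | O=Cc1c(O)cccc1O | starting material
12 | 2,6-bis(tert-butyldimethylsilyloxy)benzaldehyde | O=Cc1c(O[Si](C)(C)C(C)(C)C)cccc1O[Si](C)(C)C(C)(C)C | intermediate
13 | [2,6-bis(tert-butyldimethylsilyloxy)phenyl]methanol | OCc1c(O[Si](C)(C)C(C)(C)C)cccc1O[Si](C)(C)C(C)(C)C | intermediate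
14 | 1-[7-{[2,6-bis(tert-butyldimethylsilyloxy)phenyl]methoxy}-5-methoxy-2,2-dimethyl-8-(3-methylbut-2-enyl)-2H-chromen-6-yl]ethanone | CC(=O)c1c(OC)c2C=CC(C)(C)Oc2c(CC=C(C)C)c1OCc1c(O[Si](C)(C)C(C)(C)C)cccc1O[Si](C)(C)C(C)(C)C | intermediate
15 | 4,4,4-trifluoro-1-aryl-butane-1,3-dione from 14 (aryl as in 14; formed in the flask) | O=C(CC(=O)C(F)(F)F)c1c(OC)c2C=CC(C)(C)Oc2c(CC=C(C)C)c1OCc1c(O[Si](C)(C)C(C)(C)C)cccc1O[Si](C)(C)C(C)(C)C | intermediate
16 | 2-diazo-1-aryl-ethanone from 14 (aryl as in 14) | [N-]=[N+]=CC(=O)c1c(OC)c2C=CC(C)(C)Oc2c(CC=C(C)C)c1OCc1c(O[Si](C)(C)C(C)(C)C)cccc1O[Si](C)(C)C(C)(C)C | intermediate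
17 | (2R)-2-[2,6-bis(tert-butyldimethylsilyloxy)phenyl]-5-methoxy-8,8-dimethyl-10-(3-methylbut-2-enyl)-2,3-dihydropyrano[3,2-g]chromen-4-one | COc1c2c(c(CC=C(C)C)c3c1C(=O)C[C@@H](O3)c1c(O[Si](C)(C)C(C)(C)C)cccc1O[Si](C)(C)C(C)(C)C)OC(C)(C)C=C2 | intermediate
18 | (2R)-2-(2,6-dihydroxyphenyl)-5-methoxy-8,8-dimethyl-10-(3-methylbut-2-enyl)-2,3-dihydropyrano[3,2-g]chromen-4-one (formed in the flask) | COc1c2c(c(CC=C(C)C)c3c1C(=O)C[C@@H](O3)c1c(O)cccc1O)OC(C)(C)C=C2 | intermediate
19 | CNP0170313.2: bridged hemiketal of 18, 2'-oxygen bonded to C4, OH on C4, (2R,4R), 6,12-methanodibenzo[b,f][1,5]dioxocin core | COc1c2c(c(CC=C(C)C)c3c1[C@@]1(O)C[C@@H](O3)c3c(O)cccc3O1)OC(C)(C)C=C2 | target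

**Count**

Total steps: 10. Longest linear sequence: 8 (steps 1, 2, 3, 4, 7, 8, 9, 10); steps 5 and 6 form the ring B branch.

**Steps most likely to fail, with fallbacks**

Step 9. The carbenoid may be captured by the lone pair of the benzyl ether oxygen, and migration of the benzyl group within the resulting oxonium ylide would divert material from the six-ring closure. The two benzylic hydrogens may also be differentiated only weakly. The fallback forms the same C3–C2 bond by an oxidative route and sets out from 14. The lithium enolate (LiN(SiMe3)2, THF, −78 °C) is acetylated with Ac2O to the enol acetate F1. DDQ with 2,6-dichloropyridine and LiClO4 in 1,2-dichloroethane abstracts hydride from the O1–CH2–aryl carbon, and the aryl-stabilised oxocarbenium ion is captured by the enol acetate in a 6-endo cyclisation to give the racemic flavanone F2. Preparative HPLC on a cellulose tris(3,5-dimethylphenylcarbamate) phase separates the (2R) enantiomer from the (2S) enantiomer F3. The route is rejoined at 17.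

Step 2. The allyl group may migrate to the wrong ortho carbon (C5 instead of C3), giving a regioisomer mixture. The fallback sets out from 1 and moves the allyl group to the other oxygen, where only one ortho carbon is free. The non-chelated 4-OH is protected (MOMCl, iPr2NEt, CH2Cl2, 0 °C) as the methoxymethyl ether F4. The chelated 2-OH is allylated under forcing conditions (allyl bromide, K2CO3, DMF, 60 °C) to the 2-allyl ether F5. Claisen rearrangement (PhNEt2, 200 °C) can then reach only C3, because C1 carries the acetyl group, and gives F6. HCl in MeOH removes the methoxymethyl group, and the route is rejoined at 5.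

Step 7. The redox condensation may stall because both partners carry two ortho substituents, with N-alkylation of the reduced azodicarboxylate taking over. The fallback sets out from 13 and uses a preformed electrophile under silver assistance. CBr4 and PPh3 in CH2Cl2 at 0 °C convert 13 into the benzylic bromide F7, which is used at once. Phenol 10 is then alkylated with F7 and Ag2O in CH2Cl2 at rt, where halide abstraction drives ionisation of the electron-rich benzyl bromide and the fully substituted ring A can react only at oxygen. The route is rejoined at 14.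

**Further compounds**

F1 | step 9 | enol acetate of 14: 1-aryl-vinyl acetate (aryl as in 14) | CC(=O)OC(=C)c1c(OC)c2C=CC(C)(C)Oc2c(CC=C(C)C)c1OCc1c(O[Si](C)(C)C(C)(C)C)cccc1O[Si](C)(C)C(C)(C)C
F2 | step 9 | racemic 2-[2,6-bis(tert-butyldimethylsilyloxy)phenyl]-5-methoxy-8,8-dimethyl-10-(3-methylbut-2-enyl)-2,3-dihydropyrano[3,2-g]chromen-4-one | COc1c2c(c(CC=C(C)C)c3c1C(=O)CC(O3)c1c(O[Si](C)(C)C(C)(C)C)cccc1O[Si](C)(C)C(C)(C)C)OC(C)(C)C=C2
F3 | step 9 | (2S) enantiomer of 17 | COc1c2c(c(CC=C(C)C)c3c1C(=O)C[C@H](O3)c1c(O[Si](C)(C)C(C)(C)C)cccc1O[Si](C)(C)C(C)(C)C)OC(C)(C)C=C2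
F4 | step 2 | 1-[2-hydroxy-6-methoxy-4-(methoxymethoxy)phenyl]ethanone | CC(=O)c1c(O)cc(OCOC)cc1OC
F5 | step 2 | 1-[2-(allyloxy)-6-methoxy-4-(methoxymethoxy)phenyl]ethanone | CC(=O)c1c(OCC=C)cc(OCOC)cc1OC
F6 | step 2 | 1-[3-allyl-2-hydroxy-6-methoxy-4-(methoxymethoxy)phenyl]ethanone | CC(=O)c1c(O)c(CC=C)c(OCOC)cc1OC
F7 | step 7 | [2,6-bis(tert-butyldimethylsilyloxy)phenyl]methyl bromide | BrCc1c(O[Si](C)(C)C(C)(C)C)cccc1O[Si](C)(C)C(C)(C)C
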